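**Retrosynthetic overview**
1. Ketoemblide ⇐ lactonisation of the C8 tertiary hydroxyl onto the C20 acid of a 14-membered hydroxy acid (the seven-membered lactone is the last ring).
2. 14-Membered carbocycle ⇐ intramolecular B-alkyl Suzuki coupling C10–C11 (vinyl on C8 + (Z)-enol triflate on C12); this is the first ring formed.
3. C3=C4 of the dienoate ⇐ intermolecular Z-selective Horner–Wadsworth–Emmons reaction of a keto phosphonate with an enal.
4. Keto phosphonate ⇐ Michael addition to an α'-hydroxy enone, which comes from a catalytic enantioselective 1,2-vinyl shift (α-ketol rearrangement) of an achiral divinyl ketol; this sets C8, the only stereocentre.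
5. Enal triflate ⇐ alkyne hydroalumination/iodination, B-alkyl Suzuki coupling, formylation, enol triflation, oxidation.

Atom labels C1–C20 are cembrane numbering: C1 carries isopropyl, C4 carries CO2Me (C18), C7 is the ketone, C8 the carbinol (C19 methyl), C12 carries the lactone carbonyl C20.
Assumption: the (S,S)-ligand in step 3 is taken to give (S)-5; if the sense of induction is the opposite, the (R,R)-ligand is used.
Assumption: tert-butyl but-3-enoate 11 is the commercial tert-butyl-protected form of but-3-enoic acid; the tert-butyl group is only a protecting group and is removed in step 13.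

**Step 1**
Reactants: 1 ethyl (2R)-2-hydroxypropanoate; 2 vinylmagnesium bromide
Product: 3 (2R)-3-ethenylpent-4-ene-2,3-diol
Conditions: 2 (3.5 equiv), CeCl3 (3.5 equiv), THF, −78 → 0 °C; aq. NH4Cl
Reagents that add atoms: none
Why: Double 1,2-addition of the vinyl organometallic to the ester (Grignard ester addition) gives the divinyl carbinol, CeCl3 suppresses conjugate addition to the intermediate vinyl ketone, and the lactate stereocentre is irrelevant because it is oxidised in step 2.

**Step 2**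
Reactants: 3 (2R)-3-ethenylpent-4-ene-2,3-diol
Product: 4 3-ethenyl-3-hydroxypent-4-en-2-one
Conditions: IBX (1.5 equiv), DMSO, 23 °C
Reagents that add atoms: none
Why: IBX (hypervalent-iodine alcohol oxidation) converts the secondary hydroxyl of the 1,2-diol into the ketone without glycol cleavage and cannot oxidise the tertiary hydroxyl.

**Step 3**
Reactants: 4 3-ethenyl-3-hydroxypent-4-en-2-one
Product: 5 (4S)-4-hydroxy-4-methylhexa-1,5-dien-3-one
Conditions: Sc(OTf)3 (10 mol%), (S,S)-2,6-bis(4-phenyl-4,5-dihydrooxazol-2-yl)pyridine (12 mol%), 4 Å MS, CH2Cl2, 0 → 23 °C; stopped at full conversion, filtered through silica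
Reagents that add atoms: none
Why: Proposed new method: a catalytic enantioselective, desymmetrising α-ketol (acyloin) rearrangement with 1,2-vinyl migration, in which the ketol binds the chiral Sc(OTf)3–pybox complex as a five-membered O,O-chelate that activates the acetyl carbonyl and holds the two enantiotopic vinyl groups on opposite faces of the chelate plane, so that the ligand lets only one of them shift suprafacially (bridged, cyclopropylcarbinyl-like transition state) onto the carbonyl carbon and the new C8 carbinol centre forms as one enantiomer, the shift being driven by the gain of enone conjugation while back reaction and methyl shift are slower; the closest known reaction type is the chiral Lewis-acid-catalysed α-ketol rearrangement of cyclic tertiary α-hydroxy ketones (ring expansion by alkyl or aryl shift), which has not been shown for an acyclic divinyl carbinol.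

**Step 4**
Reactants: 6 methyl bromoacetate
Product: 7 methyl 2-(diphenoxyphosphoryl)acetate
Conditions: (PhO)2P(O)H, Et3N, CH2Cl2, 0 → 23 °C
Reagents that add atoms: diphenyl phosphite, O=[PH](Oc1ccccc1)Oc1ccccc1
Why: Michaelis–Becker alkylation of the phosphite with the α-bromo ester gives the diaryl (Ando-type) phosphonoacetate needed for Z-selective olefination.

**Step 5**
Reactants: 5 (4S)-4-hydroxy-4-methylhexa-1,5-dien-3-one; 7 methyl 2-(diphenoxyphosphoryl)acetate
Product: 8 methyl (6S)-2-(diphenoxyphosphoryl)-6-hydroxy-6-methyl-5-oxooct-7-enoate (1:1 epimers at C2)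
Conditions: 7 (2 equiv), DBU (10 mol%), THF, 0 °C
Reagents that add atoms: none
Why: Base-catalysed Michael addition of the phosphonate-stabilised carbanion to the unhindered vinyl ketone forms C4–C5; excess 7 prevents double addition, and the new C2 centre is destroyed in step 11.

**Step 6**
Reactants: 9 4-methylpent-2-yn-1-ol
Product: 10 (2Z)-3-iodo-4-methylpent-2-en-1-ol
Conditions: NaAlH2(OCH2CH2OMe)2 (1.5 equiv), THF, 0 → 23 °C; then I2, −78 → 0 °C
Reagents that add atoms: iodine, II
Why: Hydroxyl-directed trans-hydroalumination of the propargylic alcohol places aluminium on C3 cis to CH2OH, and iodinolysis with retention gives the (Z)-vinyl iodide, which fixes the C1=C2 geometry of the target.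

**Step 7**
Reactants: 11 tert-butyl but-3-enoate; 10 (2Z)-3-iodo-4-methylpent-2-en-1-ol
Product: 13 tert-butyl (5E)-7-hydroxy-5-(propan-2-yl)hept-5-enoate, via tert-butyl 4-(9-borabicyclo[3.3.1]nonan-9-yl)butanoate 12 (not isolated)
Conditions: 11, 9-BBN, THF, 0 → 23 °C; then 10, Pd(dppf)Cl2 (5 mol%), AsPh3, Cs2CO3, DMF/H2O, 23 °C
Reagents that add atoms: none
Why: 9-BBN hydroborates the terminal alkene at the terminal carbon, and the B-alkyl Suzuki–Miyaura coupling with the vinyl iodide forms C14–C1 with retention of alkene geometry and tolerates the free hydroxyl and the ester.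

**Step 8**
Reactants: 13 tert-butyl (5E)-7-hydroxy-5-(propan-2-yl)hept-5-enoate; 14 ethyl formate
Product: 15 tert-butyl (5E)-2-formyl-7-hydroxy-5-(propan-2-yl)hept-5-enoate (mainly the hydroxymethylidene enol)
Conditions: LiN(iPr)2 (2.2 equiv), THF, −78 °C; then 14, −78 → 0 °C; K2CO3, MeOH work-up
Reagents that add atoms: none
Why: Crossed Claisen condensation (α-formylation) of the ester enolate, generated beside the lithium alkoxide, installs C11 and is driven by deprotonation of the β-formyl ester; the brief K2CO3/MeOH treatment cleaves any O-formate.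

**Step 9**
Reactants: 15 tert-butyl (5E)-2-formyl-7-hydroxy-5-(propan-2-yl)hept-5-enoate
Product: 16 tert-butyl (2Z,5E)-7-hydroxy-5-(propan-2-yl)-2-{[(trifluoromethanesulfonyl)oxy]methylidene}hept-5-enoate
Conditions: NaH (1.05 equiv), THF, 0 °C; then PhNTf2, 0 → 23 °C
Reagents that add atoms: N,N-bis(trifluoromethanesulfonyl)aniline, FC(F)(F)S(=O)(=O)N(c1ccccc1)S(=O)(=O)C(F)(F)F
Why: The chelated sodium enolate of the α-formyl ester (enolate oxygen cis to the ester) is O-triflated to the (Z)-enol triflate, which sets the C11=C12 geometry, while one equivalent of base leaves the far less acidic primary alcohol untouched.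

**Step 10**
Reactants: 16 tert-butyl (2Z,5E)-7-hydroxy-5-(propan-2-yl)-2-{[(trifluoromethanesulfonyl)oxy]methylidene}hept-5-enoate
Product: 17 tert-butyl (2Z,5E)-7-oxo-5-(propan-2-yl)-2-{[(trifluoromethanesulfonyl)oxy]methylidene}hept-5-enoate
Conditions: MnO2 (15 equiv), CH2Cl2, 23 °C
Reagents that add atoms: none
Why: MnO2 oxidises only the allylic primary alcohol to the enal and leaves the enol triflate and the ester alone.

**Step 11**
Reactants: 8 methyl (6S)-2-(diphenoxyphosphoryl)-6-hydroxy-6-methyl-5-oxooct-7-enoate; 17 tert-butyl (2Z,5E)-7-oxo-5-(propan-2-yl)-2-{[(trifluoromethanesulfonyl)oxy]methylidene}hept-5-enoate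
Product: 18 1-tert-butyl 9-methyl (2Z,5E,7Z)-8-[(4S)-4-hydroxy-4-methyl-3-oxohex-5-en-1-yl]-5-(propan-2-yl)-2-{[(trifluoromethanesulfonyl)oxy]methylidene}nona-5,7-dienedioate
Conditions: 8, NaH (1.05 equiv), THF, −78 °C; then 17, −78 → −20 °C
Reagents that add atoms: none
Why: Ando-type Z-selective Horner–Wadsworth–Emmons olefination forms C3=C4 with the ester cis to C2 (about 9:1 expected, minor isomer removed by chromatography), and the hindered ketone and the enol triflate do not compete with the aldehyde at low temperature.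

**Step 12**
Reactants: 18 1-tert-butyl 9-methyl (2Z,5E,7Z)-8-[(4S)-4-hydroxy-4-methyl-3-oxohex-5-en-1-yl]-5-(propan-2-yl)-2-{[(trifluoromethanesulfonyl)oxy]methylidene}nona-5,7-dienedioate
Product: 20 1-tert-butyl 9-methyl (1Z,5S,9Z,11E)-5-hydroxy-5-methyl-6-oxo-12-(propan-2-yl)cyclotetradeca-1,9,11-triene-1,9-dicarboxylate, via B-alkyl-9-BBN adduct 19 (not isolated)
Conditions: 9-BBN (1.5 equiv), THF, 0 → 23 °C; then slow addition to Pd(dppf)Cl2 (20 mol%), AsPh3, Cs2CO3, THF/DMF/H2O, 23 °C, 0.002 M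
Reagents that add atoms: none
Why: 9-BBN adds to the only monosubstituted alkene (the α-branched ketone is reduced more slowly), and the intramolecular B-alkyl Suzuki–Miyaura coupling with the β-triflyloxy acrylate at high dilution forms C10–C11 and the 14-membered ring with retention of the triflate geometry.

**Step 13**
Reactants: 20 1-tert-butyl 9-methyl (1Z,5S,9Z,11E)-5-hydroxy-5-methyl-6-oxo-12-(propan-2-yl)cyclotetradeca-1,9,11-triene-1,9-dicarboxylate
Product: 21 (1Z,5S,9Z,11E)-5-hydroxy-9-(methoxycarbonyl)-5-methyl-6-oxo-12-(propan-2-yl)cyclotetradeca-1,9,11-triene-1-carboxylic acid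
Conditions: TFA/CH2Cl2 (1:4), 0 → 23 °C
Reagents that add atoms: none
Why: Acidolysis of the tert-butyl ester (loss of isobutene) frees only the C20 acid, while the methyl ester and the tertiary α-ketol, which cannot ionise next to the carbonyl, stay intact.

**Step 14**
Reactants: 21 (1Z,5S,9Z,11E)-5-hydroxy-9-(methoxycarbonyl)-5-methyl-6-oxo-12-(propan-2-yl)cyclotetradeca-1,9,11-triene-1-carboxylic acid
Product: 22 ketoemblide
Conditions: 2,4,6-Cl3C6H2COCl, Et3N, THF, 23 °C; then DMAP, toluene, 60 °C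
Reagents that add atoms: none
Why: Yamaguchi lactonisation activates only the C20 acid as a mixed anhydride, and the C8 hydroxyl, held on the same side as C20 by the C11=C12 geometry, closes the seven-membered lactone without touching the C8 configuration.

**Compound list**
1 | ethyl (2R)-2-hydroxypropanoate (ethyl (R)-lactate) | C[C@@H](O)C(=O)OCC | starting material
2 | vinylmagnesium bromide | C=C[Mg]Br | starting material
3 | (2R)-3-ethenylpent-4-ene-2,3-diol | C[C@@H](O)C(O)(C=C)C=C | intermediate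
4 | 3-ethenyl-3-hydroxypent-4-en-2-one | CC(=O)C(O)(C=C)C=C | intermediate
5 | (4S)-4-hydroxy-4-methylhexa-1,5-dien-3-one | C=C[C@](C)(O)C(=O)C=C | intermediate
6 | methyl bromoacetate | COC(=O)CBr | starting material
7 | methyl 2-(diphenoxyphosphoryl)acetate | COC(=O)CP(=O)(Oc1ccccc1)Oc1ccccc1 | intermediate
8 | methyl (6S)-2-(diphenoxyphosphoryl)-6-hydroxy-6-methyl-5-oxooct-7-enoate (C2 epimers) | COC(=O)C(CCC(=O)[C@@](C)(O)C=C)P(=O)(Oc1ccccc1)Oc1ccccc1 | intermediate
9 | 4-methylpent-2-yn-1-ol | CC(C)C#CCO | starting material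
10 | (2Z)-3-iodo-4-methylpent-2-en-1-ol | OC/C=C(\I)C(C)C | intermediate
11 | tert-butyl but-3-enoate | C=CCC(=O)OC(C)(C)C | starting material
12 | tert-butyl 4-(9-borabicyclo[3.3.1]nonan-9-yl)butanoate | CC(C)(C)OC(=O)CCCB1C2CCCC1CCC2 | intermediate
13 | tert-butyl (5E)-7-hydroxy-5-(propan-2-yl)hept-5-enoate | OC/C=C(\CCCC(=O)OC(C)(C)C)C(C)C | intermediate
14 | ethyl formate | CCOC=O | starting material
15 | tert-butyl (5E)-2-formyl-7-hydroxy-5-(propan-2-yl)hept-5-enoate (aldehyde tautomer drawn) | OC/C=C(\CCC(C=O)C(=O)OC(C)(C)C)C(C)C | intermediate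
16 | tert-butyl (2Z,5E)-7-hydroxy-5-(propan-2-yl)-2-{[(trifluoromethanesulfonyl)oxy]methylidene}hept-5-enoate | OC/C=C(\CC/C(=C/OS(=O)(=O)C(F)(F)F)C(=O)OC(C)(C)C)C(C)C | intermediate
17 | tert-butyl (2Z,5E)-7-oxo-5-(propan-2-yl)-2-{[(trifluoromethanesulfonyl)oxy]methylidene}hept-5-enoate | O=C/C=C(\CC/C(=C/OS(=O)(=O)C(F)(F)F)C(=O)OC(C)(C)C)C(C)C | intermediate
18 | 1-tert-butyl 9-methyl (2Z,5E,7Z)-8-[(4S)-4-hydroxy-4-methyl-3-oxohex-5-en-1-yl]-5-(propan-2-yl)-2-{[(trifluoromethanesulfonyl)oxy]methylidene}nona-5,7-dienedioate | COC(=O)/C(CCC(=O)[C@@](C)(O)C=C)=C\C=C(\C(C)C)CC/C(C(=O)OC(C)(C)C)=C/OS(=O)(=O)C(F)(F)F | intermediate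
19 | 1-tert-butyl 9-methyl (2Z,5E,7Z)-8-[(4S)-6-(9-borabicyclo[3.3.1]nonan-9-yl)-4-hydroxy-4-methyl-3-oxohexyl]-5-(propan-2-yl)-2-{[(trifluoromethanesulfonyl)oxy]methylidene}nona-5,7-dienedioate | COC(=O)/C(CCC(=O)[C@@](C)(O)CCB1C2CCCC1CCC2)=C\C=C(\C(C)C)CC/C(C(=O)OC(C)(C)C)=C/OS(=O)(=O)C(F)(F)F | intermediate
20 | 1-tert-butyl 9-methyl (1Z,5S,9Z,11E)-5-hydroxy-5-methyl-6-oxo-12-(propan-2-yl)cyclotetradeca-1,9,11-triene-1,9-dicarboxylate | COC(=O)/C1=C\C=C(\C(C)C)CC/C(C(=O)OC(C)(C)C)=C/CC[C@](C)(O)C(=O)CC1 | intermediate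
21 | (1Z,5S,9Z,11E)-5-hydroxy-9-(methoxycarbonyl)-5-methyl-6-oxo-12-(propan-2-yl)cyclotetradeca-1,9,11-triene-1-carboxylic acid | COC(=O)/C1=C\C=C(\C(C)C)CC/C(C(=O)O)=C/CC[C@](C)(O)C(=O)CC1 | intermediate
22 | ketoemblide (14-membered carbocycle bridged by the seven-membered C20–O–C8 lactone, C8 S) | COC(=O)/C1=C\C=C(\C(C)C)CCC2=CCC[C@](C)(OC2=O)C(=O)CC1 | target

**Step count and risks**
Total: 14 steps. Longest linear sequence: 9 steps (9 → 22 through steps 6–14).

Most likely to fail, first: step 3, the proposed new rearrangement (low enantioselectivity, back reaction, or ionisation of the bis-allylic carbinol). The fallback is known chemistry (self-regeneration of the lactate stereocentre, then Grignard addition to the dioxolanone); it sets out from 1, uses 2, and comes back at 5. Compound 1 is saponified (LiOH, THF/H2O) to (2R)-2-hydroxypropanoic acid F1, which is condensed with pivalaldehyde (TsOH, pentane, water separator) to the cis acetal (2R,5R)-2-tert-butyl-5-methyl-1,3-dioxolan-4-one F2. Its lithium enolate (LiN(iPr)2, THF, −78 °C) adds to acetaldehyde on the face opposite the tert-butyl group to give (2R,5S)-2-tert-butyl-5-(1-hydroxyethyl)-5-methyl-1,3-dioxolan-4-one F3. Dehydration with the Burgess reagent gives (2R,5S)-2-tert-butyl-5-ethenyl-5-methyl-1,3-dioxolan-4-one F4. One equivalent of 2 adds to the carbonyl of F4 at −78 °C, and acidic work-up releases pivalaldehyde and gives 5.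

Second: step 12 (9-BBN may reduce the C7 ketone, and the macrocyclic coupling may give oligomers). The fallback removes the ketone before hydroboration and closes the ring by olefination instead; it sets out from 8, uses 16, and comes back at 20. Compound 8 is reduced (NaBH4, CeCl3·7H2O, MeOH, −40 °C) to methyl (6S)-2-(diphenoxyphosphoryl)-5,6-dihydroxy-6-methyloct-7-enoate F5. Hydroboration with 9-BBN gives methyl (6S)-8-(9-borabicyclo[3.3.1]nonan-9-yl)-2-(diphenoxyphosphoryl)-5,6-dihydroxy-6-methyloctanoate F6 (not isolated), which is coupled with 16 (Pd(dppf)Cl2, AsPh3, Cs2CO3, DMF/H2O) to give 1-tert-butyl 11-methyl (2Z,6S)-10-(diphenoxyphosphoryl)-6,7-dihydroxy-2-[(3E)-5-hydroxy-3-(propan-2-yl)pent-3-en-1-yl]-6-methylundec-2-enedioate F7. IBX in DMSO oxidises the secondary and the allylic primary hydroxyl to give 1-tert-butyl 11-methyl (2Z,6S)-10-(diphenoxyphosphoryl)-6-hydroxy-6-methyl-7-oxo-2-[(3E)-5-oxo-3-(propan-2-yl)pent-3-en-1-yl]undec-2-enedioate F8. NaH in THF at high dilution then closes the 14-membered ring by intramolecular Horner–Wadsworth–Emmons reaction to give 20.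

Third: step 14 (acylation of the hindered tertiary hydroxyl across the ring). The fallback makes the ester bond first, between small fragments, and closes the lactone ring by C–C coupling; it sets out from 17, uses 8, and comes back at 22. Compound 17 is treated with TFA to give (2Z,5E)-7-oxo-5-(propan-2-yl)-2-{[(trifluoromethanesulfonyl)oxy]methylidene}hept-5-enoic acid F9. F9 is esterified with the tertiary hydroxyl of 8 ((4-NO2C6H4CO)2O, Sc(OTf)3 cat., MeCN) to give (3S)-7-(diphenoxyphosphoryl)-8-methoxy-3-methyl-4,8-dioxooct-1-en-3-yl (2Z,5E)-7-oxo-5-(propan-2-yl)-2-{[(trifluoromethanesulfonyl)oxy]methylidene}hept-5-enoate F10. NaH in THF at high dilution closes the 13-membered macrolactone methyl (3Z,6E,8Z,13S)-13-ethenyl-13-methyl-2,12-dioxo-6-(propan-2-yl)-3-{[(trifluoromethanesulfonyl)oxy]methylidene}-1-oxacyclotrideca-6,8-diene-9-carboxylate F11 by Horner–Wadsworth–Emmons reaction. Hydroboration of its vinyl group with 9-BBN gives methyl (3Z,6E,8Z,13S)-13-[2-(9-borabicyclo[3.3.1]nonan-9-yl)ethyl]-13-methyl-2,12-dioxo-6-(propan-2-yl)-3-{[(trifluoromethanesulfonyl)oxy]methylidene}-1-oxacyclotrideca-6,8-diene-9-carboxylate F12 (not isolated), and Pd(dppf)Cl2, AsPh3, Cs2CO3 close the seven-membered ring (C10–C11) to give 22.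

**Further compounds**
F1 | step 3 | (2R)-2-hydroxypropanoic acid | C[C@@H](O)C(=O)O
F2 | step 3 | (2R,5R)-2-tert-butyl-5-methyl-1,3-dioxolan-4-one | C[C@H]1O[C@@H](C(C)(C)C)OC1=O
F3 | step 3 | (2R,5S)-2-tert-butyl-5-(1-hydroxyethyl)-5-methyl-1,3-dioxolan-4-one | C[C@@]1(C(C)O)O[C@@H](C(C)(C)C)OC1=O
F4 | step 3 | (2R,5S)-2-tert-butyl-5-ethenyl-5-methyl-1,3-dioxolan-4-one | C[C@@]1(C=C)O[C@@H](C(C)(C)C)OC1=O
F5 | step 12 | methyl (6S)-2-(diphenoxyphosphoryl)-5,6-dihydroxy-6-methyloct-7-enoate | COC(=O)C(CCC(O)[C@@](C)(O)C=C)P(=O)(Oc1ccccc1)Oc1ccccc1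
F6 | step 12 | methyl (6S)-8-(9-borabicyclo[3.3.1]nonan-9-yl)-2-(diphenoxyphosphoryl)-5,6-dihydroxy-6-methyloctanoate | COC(=O)C(CCC(O)[C@@](C)(O)CCB1C2CCCC1CCC2)P(=O)(Oc1ccccc1)Oc1ccccc1
F7 | step 12 | 1-tert-butyl 11-methyl (2Z,6S)-10-(diphenoxyphosphoryl)-6,7-dihydroxy-2-[(3E)-5-hydroxy-3-(propan-2-yl)pent-3-en-1-yl]-6-methylundec-2-enedioate | COC(=O)C(CCC(O)[C@@](C)(O)CC/C=C(C(=O)OC(C)(C)C)/CC/C(=C\CO)C(C)C)P(=O)(Oc1ccccc1)Oc1ccccc1
F8 | step 12 | 1-tert-butyl 11-methyl (2Z,6S)-10-(diphenoxyphosphoryl)-6-hydroxy-6-methyl-7-oxo-2-[(3E)-5-oxo-3-(propan-2-yl)pent-3-en-1-yl]undec-2-enedioate | COC(=O)C(CCC(=O)[C@@](C)(O)CC/C=C(C(=O)OC(C)(C)C)/CC/C(=C\C=O)C(C)C)P(=O)(Oc1ccccc1)Oc1ccccc1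
F9 | step 14 | (2Z,5E)-7-oxo-5-(propan-2-yl)-2-{[(trifluoromethanesulfonyl)oxy]methylidene}hept-5-enoic acid | O=C/C=C(\CC/C(=C/OS(=O)(=O)C(F)(F)F)C(=O)O)C(C)C
F10 | step 14 | (3S)-7-(diphenoxyphosphoryl)-8-methoxy-3-methyl-4,8-dioxooct-1-en-3-yl (2Z,5E)-7-oxo-5-(propan-2-yl)-2-{[(trifluoromethanesulfonyl)oxy]methylidene}hept-5-enoate | COC(=O)C(CCC(=O)[C@](C)(C=C)OC(=O)/C(CC/C(=C\C=O)C(C)C)=C\OS(=O)(=O)C(F)(F)F)P(=O)(Oc1ccccc1)Oc1ccccc1
F11 | step 14 | methyl (3Z,6E,8Z,13S)-13-ethenyl-13-methyl-2,12-dioxo-6-(propan-2-yl)-3-{[(trifluoromethanesulfonyl)oxy]methylidene}-1-oxacyclotrideca-6,8-diene-9-carboxylate | COC(=O)/C1=C\C=C(\C(C)C)CC/C(=C/OS(=O)(=O)C(F)(F)F)C(=O)O[C@@](C)(C=C)C(=O)CC1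
F12 | step 14 | methyl (3Z,6E,8Z,13S)-13-[2-(9-borabicyclo[3.3.1]nonan-9-yl)ethyl]-13-methyl-2,12-dioxo-6-(propan-2-yl)-3-{[(trifluoromethanesulfonyl)oxy]methylidene}-1-oxacyclotrideca-6,8-diene-9-carboxylate | COC(=O)/C1=C\C=C(\C(C)C)CC/C(=C/OS(=O)(=O)C(F)(F)F)C(=O)O[C@@](C)(CCB2C3CCCC2CCC3)C(=O)CC1
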